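## Analysis of the target

The target 16 is a 3',8''-linked biflavone with no stereocentre: flavone 1 (benzo ring A, pyranone ring C, 2-aryl ring B; atoms C2–C8a and C1'–C6') carries methyl ethers at C7 and C4', and flavone 2 (benzo ring D, pyranone ring F, 2-aryl ring E; atoms C2''–C8a'' and C1'''–C6''') carries free hydroxyls at C7'' and C4'''. The two halves are joined by a single bond from C3' of ring B to C8'' of ring D. This axis has three oxygen-bearing ortho carbons (C4', C7'', C8a'') and one C–H (C2') and is drawn without configuration, so nothing has to be controlled there. The sensitive groups are the phenols and the two γ-pyranones, which open at C2 or C2'' under hydroxide or alkoxide and whose C2=C3 bonds can be over-reduced; strongly basic nucleophiles and forcing reductions should therefore be kept away from late intermediates. The first difficulty is that the biaryl bond ends at C8'', a carbon flanked by O7'' and the ring oxygen O1'', so an intermolecular coupling there is crowded. The second is that four oxygen substituents of the same kind need different fates, two methylated on flavone 1 and two free on flavone 2. The strategy rests on the fact that O4' on ring B and O7'' on ring D both stand ortho to the axis, as in a 2,2'-biphenol, so that one silicon atom can bridge them and hold C8'' over C3'. Because ring B of a 4'-oxygenated flavone has two equivalent ortho C–H positions (C3' and C5'), only ring D needs a halogen.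

## Retrosynthetic reasoning

**16 ⇒ 15.** The two benzyl–oxygen bonds at O7'' and O4''' are cut last. Carrying both phenols of flavone 2 as benzyl ethers lets the final step be a neutral hydrogenolysis that leaves the methyl ethers and both pyranones alone.

**15 ⇒ 14 ⇒ 13.** The O4'–methyl bond and then the O7''–benzyl bond are cut, leading back to diol 13. This detour is the price of the tether: the key step needs O4' and O7'' free for silicon, so they emerge together and must be told apart afterwards. The 7''-hydroxyl is para to the C4'' carbonyl (a vinylogous acid), whereas the 4'-hydroxyl reaches the C4 carbonyl only through the C2=C3 bond. The forward sequence must therefore benzylate the more acidic 7''-oxygen under a weak base and then methylate the remaining phenol.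

**13 ⇒ 12.** O4' and O7'' are reconnected through a di-tert-butylsilylene unit, giving the seven-membered dioxasilepine 12. Nothing is gained in the skeleton; the bridge exists only to make the biaryl bond formation intramolecular, and the forward step is a fluoride-mediated cleavage of two aryl Si–O bonds.

**12 ⇒ 11 (key disconnection).** The C3'–C8'' bond is cut. It is the only bond between two otherwise ordinary flavones, so cutting it reduces the problem to two monoflavones that each take two or three steps. Cutting it inside the tether means ring B needs no boron or halogen. The forward reaction must insert palladium into the C8''–Br bond of 11 and cleave the C3'–H bond of ring B, closing the seven-membered ring.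

**11 ⇒ 9 + 4 (through 10).** The two Si–O bonds are cut. The forward order matters: the hindered, weakly nucleophilic bromophenol 9 should be silylated first, giving chlorosilane 10, and the unhindered phenol 4 should then displace the remaining, more shielded chloride.

**9 ⇒ 8.** The C8''–Br bond is cut. In a 7-hydroxyflavone the carbon between the hydroxyl and the ring oxygen is the most nucleophilic, so electrophilic bromination of 8 should mark exactly the carbon that will carry the biaryl bond.

**8 ⇒ 7 ⇒ 5 + 6.** Pyranone ring F is opened at O1''–C2'' to the 2'-hydroxychalcone 7, whose enone C=C bond comes from an aldol condensation of ketone 5 with aldehyde 6. The 4'''-oxygen is benzylated from the outset and stays so until the last step.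

**4 ⇒ 3 ⇒ 1 + 2.** Ring C is opened in the same way to chalcone 3, made from ketone 1 and aldehyde 2. The 4'-hydroxyl is left free because it is the attachment point for silicon.

## Alternatives that were turned down

Alternative 1: Ring B is built rather than coupled, by cutting its C2'–C3' and C4'–C5' bonds.
- **Forward key step:** methyl coumalate A1 and the 8''-(methoxyethynyl)flavone A2 would undergo an inverse-demand Diels–Alder addition. The aryl-bearing alkyne carbon bonds to the electrophilic C6 of the pyranone, and decarboxylative cycloreversion then gives the methyl 3-aryl-4-methoxybenzoate A3.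
- **For:** the 4'-methoxy group arrives as a methyl ether, so the phenol differentiation of the chosen end-game disappears, and no cross-coupling at the crowded C8'' is needed. On these two points it is stronger than the chosen route.
- **Against:** A1 is a cheap and stable diene, but A2 is an acid- and heat-sensitive ynol ether that must be installed at the congested C8''. Its aryl substituent is ortho,ortho'-disubstituted, which slows the cycloaddition and pushes it towards temperatures the ynol ether may not survive. After the key step, ring C of flavone 1 still has to be built from the ester of A3 by acylation of ketone 1 and cyclodehydration, followed by debenzylation.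
- **Comparison:** the sequence is longer and more linear, and flavone 2 is carried through the most delicate chemistry. The chosen route offers two finished flavones, each made in two or three robust steps, and a ring closure of a known type.

Alternative 2: Both pyranone rings are opened at O1–C2 and O1''–C2'', leading back to the biaryl bis-chalcone A4.
- **Forward key step:** a double oxidative cyclisation under the conditions of steps 2 and 4 would give the 7'',4'''-di-O-benzyl target A5, which is the same compound as 15.
- **For:** both methyl ethers are present from the start, the cyclisation is dependable, and A5 is one hydrogenolysis from the target. Its end-game is three steps shorter than the chosen one and free of any site-selectivity question. This is the strongest competitor.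
- **Against:** the key step does not address the biaryl bond. That bond has to be made earlier by an intermolecular coupling at a carbon flanked by two oxygens, with a halogen on one ring and a metal on the other. The ring D oxygens must be differentiated (benzyl ether at C7'', free hydroxyl at C8a''). The two different chalcone arms must be grown one after the other on a biaryl that carries both a formyl and an acetyl function.
- **Comparison:** the chosen route forms the hindered bond intramolecularly, needs no functional group on ring B, and avoids the aldehyde/ketone ordering problem. It pays for this with the late phenol differentiation.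

Alternative 3: Ring F is opened at O1''–C8a'', with ring D carried as a difluoroarene.
- **Forward key step:** the enolate oxygen of the 1,3-diketone A6 would displace the fluoride ortho to the ketone under a mild carbonate base, giving the 7''-fluoro biflavone A7.
- **For:** before closure ring D is a symmetric 2,6-difluoroaryl unit, so its attachment to ring B is regiochemically unambiguous and sterically easy. The 4'-methoxy group is in place from the start.
- **Against:** A7 still has a fluorine where the target has a hydroxyl. A second substitution by an oxygen nucleophile and a deprotection must follow, with a strong alkoxide acting on a molecule whose two pyranones are prone to ring-opening at C2 and C2''. A6 must be assembled by enolate acylation next to the finished flavone 1, and 2,6-difluoroaryl boron reagents are prone to protodeboronation.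
- **Comparison:** it is longer and puts more basic, nucleophilic steps late than the chosen route, which keeps such conditions away from the pyranones and builds both heterocycles before the union.

Key step: step 7

## Route

Remark: the C3'–C8'' axis of the target is drawn without configuration; with three small oxygen-bearing ortho positions it is taken as not configurationally stable, and no control of axial chirality is planned.

Step 1
Reactants: 1 2-hydroxy-4-methoxyacetophenone; 2 4-hydroxybenzaldehyde
Product: 3 (E)-1-(2-hydroxy-4-methoxyphenyl)-3-(4-hydroxyphenyl)prop-2-en-1-one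
Conditions: KOH (50% aq., excess), EtOH, rt → 50 °C; then HCl aq.
Reagents that add atoms: none
Why: Claisen–Schmidt condensation: the methyl ketone is the only enolisable partner and the aldehyde has no α-hydrogen, and dehydration of the aldol gives the conjugated E-enone as the thermodynamic product. Concentrated base and a long reaction time offset the lower electrophilicity of the aldehyde, which is present as its phenoxide.

Step 2
Reactants: 3 (E)-1-(2-hydroxy-4-methoxyphenyl)-3-(4-hydroxyphenyl)prop-2-en-1-one
Product: 4 2-(4-hydroxyphenyl)-7-methoxy-4H-chromen-4-one (4'-hydroxy-7-methoxyflavone)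
Conditions: I2 (10 mol %), DMSO, 130 °C
Reagents that add atoms: none
Why: Iodine-catalysed oxidative cyclisation of a 2'-hydroxychalcone: 6-endo oxa-Michael closure, α-iodination and loss of HI give the pyranone, and DMSO reoxidises HI to iodine. The free 4'-phenol should be tolerated because iodine is catalytic and ring B is deactivated by the enone.

Step 3
Reactants: 5 2,4-dihydroxyacetophenone; 6 4-(benzyloxy)benzaldehyde
Product: 7 (E)-3-[4-(benzyloxy)phenyl]-1-(2,4-dihydroxyphenyl)prop-2-en-1-one
Conditions: KOH (60% aq., excess), EtOH, rt → 40 °C; then HCl aq.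
Reagents that add atoms: none
Why: Claisen–Schmidt condensation as in step 1; here the aldehyde cannot form a phenoxide and stays electrophilic, while the concentrated base compensates for the reduced acidity of the resorcinol ketone. The E-enone is again the thermodynamic product.

Step 4
Reactants: 7 (E)-3-[4-(benzyloxy)phenyl]-1-(2,4-dihydroxyphenyl)prop-2-en-1-one
Product: 8 2-[4-(benzyloxy)phenyl]-7-hydroxy-4H-chromen-4-one
Conditions: I2 (10 mol %), DMSO, 130 °C
Reagents that add atoms: none
Why: The same iodine-catalysed oxidative cyclisation as in step 2; only the hydroxyl ortho to the ketone can close the six-membered ring, so the para hydroxyl ends up as the 7''-hydroxyl. The benzyl aryl ether should survive the catalytic amount of HI.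

Step 5
Reactants: 8 2-[4-(benzyloxy)phenyl]-7-hydroxy-4H-chromen-4-one
Product: 9 2-[4-(benzyloxy)phenyl]-8-bromo-7-hydroxy-4H-chromen-4-one
Conditions: NBS (1.0 equiv), DMF, 0 °C → rt
Reagents that add atoms: N-bromosuccinimide, O=C1CCC(=O)N1Br
Why: Electrophilic aromatic bromination ortho to the free phenol; in 7-hydroxychromones the carbon between the hydroxyl and the ring oxygen (C8'') is the most nucleophilic position, as C1 is in 2-naphthol. Ring E and C3'' are deactivated by conjugation with the carbonyl, and one equivalent at low temperature limits a second bromination at C6''.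

Step 6
Reactants: 9 2-[4-(benzyloxy)phenyl]-8-bromo-7-hydroxy-4H-chromen-4-one; 4 2-(4-hydroxyphenyl)-7-methoxy-4H-chromen-4-one
Product: 11 2-[4-(benzyloxy)phenyl]-8-bromo-7-({di-tert-butyl[4-(7-methoxy-4-oxo-4H-chromen-2-yl)phenoxy]silyl}oxy)-4H-chromen-4-one, via aryloxy(di-tert-butyl)chlorosilane 10 (not isolated)
Conditions: 9, t-Bu2SiCl2 (1.1 equiv), imidazole (4 equiv), DMF, 0 °C → rt; then 4 (1.0 equiv), DMAP (0.2 equiv), 70 °C
Reagents that add atoms: di-tert-butyldichlorosilane, CC(C)(C)[Si](Cl)(Cl)C(C)(C)C
Why: Two successive nucleophilic substitutions at silicon with imidazole as base and silyl-transfer agent. The hindered, weakly nucleophilic phenol 9 is paired with the more reactive dichloride, and the two tert-butyl groups then make the remaining chloride of 10 slow enough that a second molecule of 9 does not add. The unhindered phenol 4 displaces that chloride on warming.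

Step 7
Reactants: 11 2-[4-(benzyloxy)phenyl]-8-bromo-7-({di-tert-butyl[4-(7-methoxy-4-oxo-4H-chromen-2-yl)phenoxy]silyl}oxy)-4H-chromen-4-one
Product: 12 silicon-bridged biflavone: the dibenzo[d,f][1,3,2]dioxasilepine in which Si(t-Bu)2 links O4' and O7'' and C3' is bonded to C8'' (7-methoxyflavone unit on ring B, 4'''-benzyloxyflavone unit fused at ring D)
Conditions: Pd(OAc)2 (10 mol %), PCy3·HBF4 (20 mol %), Cs2CO3 (2 equiv), PivOH (30 mol %), p-xylene, 140 °C
Reagents that add atoms: none
Why: Pd(OAc)2 is reduced by the phosphine to zerovalent palladium, which inserts into the C8''–Br bond of 11, and the O7''–Si–O4' bridge then holds the arylpalladium bromide over ring B. Exchange of bromide for pivalate or carbonate allows concerted metalation–deprotonation at C3', giving an eight-membered diarylpalladium ring (Pd, C8'', C7'', O, Si, O, C4', C3'), and reductive elimination forms the C3'–C8'' bond and returns zerovalent palladium. The closest known reaction type is the palladium-catalysed intramolecular C–H arylation of (2-bromoaryloxy)(aryloxy)di-tert-butylsilanes to dibenzo[d,f][1,3,2]dioxasilepines, of which 11 is a member with flavone substituents. The seven-membered ring (C4', C3', C8'', C7'', O, Si, O) closes by this intramolecular direct arylation; a reach to C2' or to C3 of ring C would need a larger, meta-bridged ring and is not expected. No stereocentre is formed; the biaryl axis is twisted inside the silepine and is released again in step 8. Site selectivity on ring D is fixed by the bromine at C8'', and on ring B by the tether together with the equivalence of C3' and C5'. Ring B carries the electron-poor pyranone para to O4', which acidifies the C3'–H bond and favours base-assisted metalation, and the two tert-butyl groups shield the Si–O bonds from the base and compress the O–Si–O angle so that the folded, reactive conformer is populated. Cs2CO3 takes up the HBr, and the benzyl ether, the methyl ether and both pyranones should be inert to these anhydrous, non-nucleophilic conditions.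

Step 8
Reactants: 12 silicon-bridged biflavone (dibenzodioxasilepine)
Product: 13 2-[4-(benzyloxy)phenyl]-7-hydroxy-8-[2-hydroxy-5-(7-methoxy-4-oxo-4H-chromen-2-yl)phenyl]-4H-chromen-4-one
Conditions: Bu4NF (2.2 equiv), AcOH (2.2 equiv), THF, 0 °C → rt
Reagents that add atoms: none
Why: Fluoride-mediated cleavage of both aryl Si–O bonds, driven by the strength of the Si–F bond and the good leaving-group ability of the two flavone phenoxides. Acetic acid protonates the phenoxides as they form, so the pyranones never see a strongly basic medium.

Step 9
Reactants: 13 2-[4-(benzyloxy)phenyl]-7-hydroxy-8-[2-hydroxy-5-(7-methoxy-4-oxo-4H-chromen-2-yl)phenyl]-4H-chromen-4-one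
Product: 14 7-(benzyloxy)-2-[4-(benzyloxy)phenyl]-8-[2-hydroxy-5-(7-methoxy-4-oxo-4H-chromen-2-yl)phenyl]-4H-chromen-4-one
Conditions: BnBr (1.05 equiv), KHCO3 (1.2 equiv), DMF, 50 °C
Reagents that add atoms: benzyl bromide, BrCc1ccccc1
Why: Williamson etherification under acidity control: the 7''-hydroxyl is para to the C4'' carbonyl and should be about one pKa unit more acidic than the 4'-hydroxyl, so a weak base with one equivalent of electrophile should alkylate mainly O7''. This is the pattern of 7-O-selective alkylation of 7,4'-dihydroxyflavonoids.

Step 10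
Reactants: 14 7-(benzyloxy)-2-[4-(benzyloxy)phenyl]-8-[2-hydroxy-5-(7-methoxy-4-oxo-4H-chromen-2-yl)phenyl]-4H-chromen-4-one
Product: 15 7-(benzyloxy)-2-[4-(benzyloxy)phenyl]-8-[2-methoxy-5-(7-methoxy-4-oxo-4H-chromen-2-yl)phenyl]-4H-chromen-4-one
Conditions: MeI (3 equiv), K2CO3 (2 equiv), acetone, 50 °C
Reagents that add atoms: iodomethane, CI
Why: Williamson methylation of the only remaining phenol; carbonate in acetone is not nucleophilic enough to open the pyranones.

Step 11
Reactants: 15 7-(benzyloxy)-2-[4-(benzyloxy)phenyl]-8-[2-methoxy-5-(7-methoxy-4-oxo-4H-chromen-2-yl)phenyl]-4H-chromen-4-one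
Product: 16 7-hydroxy-2-(4-hydroxyphenyl)-8-[2-methoxy-5-(7-methoxy-4-oxo-4H-chromen-2-yl)phenyl]-4H-chromen-4-one (target)
Conditions: H2 (1 atm), Pd/C (10%), THF–MeOH, rt
Reagents that add atoms: none
Why: Hydrogenolysis of both benzyl aryl ethers; the aryl methyl ethers are inert, and the vinylogous-ester C2=C3 bonds of the two pyranones are not expected to be reduced at ambient pressure if the reaction is stopped at full debenzylation.

## Compound list

1 | 2-hydroxy-4-methoxyacetophenone | CC(=O)c1ccc(OC)cc1O | starting material
2 | 4-hydroxybenzaldehyde | O=Cc1ccc(O)cc1 | starting material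
3 | (E)-1-(2-hydroxy-4-methoxyphenyl)-3-(4-hydroxyphenyl)prop-2-en-1-one | COc1ccc(C(=O)/C=C/c2ccc(O)cc2)c(O)c1 | intermediate
4 | 2-(4-hydroxyphenyl)-7-methoxy-4H-chromen-4-one | COc1ccc2c(=O)cc(-c3ccc(O)cc3)oc2c1 | intermediate
5 | 2,4-dihydroxyacetophenone | CC(=O)c1ccc(O)cc1O | starting material
6 | 4-(benzyloxy)benzaldehyde | O=Cc1ccc(OCc2ccccc2)cc1 | starting material
7 | (E)-3-[4-(benzyloxy)phenyl]-1-(2,4-dihydroxyphenyl)prop-2-en-1-one | O=C(/C=C/c1ccc(OCc2ccccc2)cc1)c1ccc(O)cc1O | intermediate
8 | 2-[4-(benzyloxy)phenyl]-7-hydroxy-4H-chromen-4-one | O=c1cc(-c2ccc(OCc3ccccc3)cc2)oc2cc(O)ccc12 | intermediate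
9 | 2-[4-(benzyloxy)phenyl]-8-bromo-7-hydroxy-4H-chromen-4-one | O=c1cc(-c2ccc(OCc3ccccc3)cc2)oc2c(Br)c(O)ccc12 | intermediate
10 | 2-[4-(benzyloxy)phenyl]-8-bromo-7-{[di-tert-butyl(chloro)silyl]oxy}-4H-chromen-4-one (formed in the flask) | CC(C)(C)[Si](Cl)(Oc1ccc2c(=O)cc(-c3ccc(OCc4ccccc4)cc3)oc2c1Br)C(C)(C)C | intermediate
11 | 2-[4-(benzyloxy)phenyl]-8-bromo-7-({di-tert-butyl[4-(7-methoxy-4-oxo-4H-chromen-2-yl)phenoxy]silyl}oxy)-4H-chromen-4-one | COc1ccc2c(=O)cc(-c3ccc(O[Si](C(C)(C)C)(C(C)(C)C)Oc4ccc5c(=O)cc(-c6ccc(OCc7ccccc7)cc6)oc5c4Br)cc3)oc2c1 | intermediate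
12 | silicon-bridged biflavone: dibenzo[d,f][1,3,2]dioxasilepine with Si(t-Bu)2 between O4' and O7'' and the C3'–C8'' bond formed | COc1ccc2c(=O)cc(-c3ccc4c(c3)-c3c(ccc5c(=O)cc(-c6ccc(OCc7ccccc7)cc6)oc35)O[Si](C(C)(C)C)(C(C)(C)C)O4)oc2c1 | intermediate
13 | 2-[4-(benzyloxy)phenyl]-7-hydroxy-8-[2-hydroxy-5-(7-methoxy-4-oxo-4H-chromen-2-yl)phenyl]-4H-chromen-4-one | COc1ccc2c(=O)cc(-c3ccc(O)c(-c4c(O)ccc5c(=O)cc(-c6ccc(OCc7ccccc7)cc6)oc45)c3)oc2c1 | intermediate
14 | 7-(benzyloxy)-2-[4-(benzyloxy)phenyl]-8-[2-hydroxy-5-(7-methoxy-4-oxo-4H-chromen-2-yl)phenyl]-4H-chromen-4-one | COc1ccc2c(=O)cc(-c3ccc(O)c(-c4c(OCc5ccccc5)ccc5c(=O)cc(-c6ccc(OCc7ccccc7)cc6)oc45)c3)oc2c1 | intermediate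
15 | 7-(benzyloxy)-2-[4-(benzyloxy)phenyl]-8-[2-methoxy-5-(7-methoxy-4-oxo-4H-chromen-2-yl)phenyl]-4H-chromen-4-one | COc1ccc2c(=O)cc(-c3ccc(OC)c(-c4c(OCc5ccccc5)ccc5c(=O)cc(-c6ccc(OCc7ccccc7)cc6)oc45)c3)oc2c1 | intermediate
16 | 7-hydroxy-2-(4-hydroxyphenyl)-8-[2-methoxy-5-(7-methoxy-4-oxo-4H-chromen-2-yl)phenyl]-4H-chromen-4-one | COc1ccc2c(=O)cc(-c3ccc(OC)c(-c4c(O)ccc5c(=O)cc(-c6ccc(O)cc6)oc45)c3)oc2c1 | target

## Step count and risk

Total step count: 11. Longest linear sequence: 9 steps (steps 3, 4, 5, 6, 7, 8, 9, 10, 11, from 5 and 6).

**Step 7 (key step).**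
- What may go wrong: base-induced cleavage or exchange of the aryloxy groups at silicon before palladium has closed the ring, since both phenoxides are stabilised by their pyranone carbonyls and leave easily. Hydrodebromination at C8'' is also possible if C–H metalation through the eight-membered palladacycle is slower than reduction of the arylpalladium intermediate.
- Fallback: an intermolecular Suzuki–Miyaura coupling that sets out from 4 and 9 and returns at 15, bypassing steps 6 to 10. From 4, ortho-iodination with N-iodosuccinimide would give 2-(4-hydroxy-3-iodophenyl)-7-methoxy-4H-chromen-4-one F1. Methylation (MeI, K2CO3) would give 2-(3-iodo-4-methoxyphenyl)-7-methoxy-4H-chromen-4-one F2. Miyaura borylation (bis(pinacolato)diboron, PdCl2(dppf), KOAc) would give the pinacol boronate 7-methoxy-2-[4-methoxy-3-(4,4,5,5-tetramethyl-1,3,2-dioxaborolan-2-yl)phenyl]-4H-chromen-4-one F3. From 9, benzylation (BnBr, K2CO3) would give 7-(benzyloxy)-2-[4-(benzyloxy)phenyl]-8-bromo-4H-chromen-4-one F4. Coupling of F3 with F4 (Pd(OAc)2, SPhos, K3PO4, toluene–water) would give 15 directly.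

**Step 6.**
- What may go wrong: incomplete displacement of the shielded chloride of 10 by 4, or redistribution of aryloxy groups at silicon under the heating needed, leading to symmetric bis(aryloxy)silanes.
- Fallback: a hydrosilane route that sets out from 9 and returns at 11. Silylation of 9 with di-tert-butylchlorosilane and imidazole would give the isolable 2-[4-(benzyloxy)phenyl]-8-bromo-7-[(di-tert-butylsilyl)oxy]-4H-chromen-4-one F5. N-Bromosuccinimide would convert its Si–H bond into the more electrophilic 7-{[bromo(di-tert-butyl)silyl]oxy} compound F6 in the flask. Addition of 4 and imidazole would then give 11 at lower temperature.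

**Step 9.**
- What may go wrong: loss of site selectivity, because the two phenols face each other across the axis and can share the proton of the monoanion, so the acidity difference may not carry over fully into alkylation at O7''. Double benzylation would also consume material.
- Fallback: an acetate detour that sets out from 13 and returns at 14. Acetylation (Ac2O, pyridine) would give the 4',7''-diacetate F7. Thiophenol with imidazole, which removes the acetate of the most acidic flavonoid phenol, would give the 4'-monoacetate with free 7''-hydroxyl F8. Benzylation (BnBr, K2CO3) would give the 7''-O-benzyl 4'-acetate F9, where any acetyl migration across the axis favours the acetate on the less acidic O4'. Methanolysis (K2CO3, MeOH) would give 14.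

**Step 5.**
- What may go wrong: bromination at C6'' instead of C8'', double bromination, or attack at C3'' of the pyranone, with a regiochemical assignment that is hard to secure.
- Fallback: build the ring with the bromine already in place, setting out from 6 and returning at 9. 2-Bromobenzene-1,3-diol F10 would be acetylated at C4 (AcOH, BF3·OEt2, 90 °C; the two open positions are equivalent) to 1-(3-bromo-2,4-dihydroxyphenyl)ethanone F11. Claisen–Schmidt condensation with 6 would give (E)-3-[4-(benzyloxy)phenyl]-1-(3-bromo-2,4-dihydroxyphenyl)prop-2-en-1-one F12. The iodine-catalysed oxidative cyclisation of step 4 would then give 9 without ambiguity.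

**Step 1.**
- What may go wrong: slow and incomplete condensation, because aldehyde 2 is present as a poorly electrophilic phenoxide, with competing disproportionation of the aldehyde in concentrated base. Step 3 uses the same reaction but its aldehyde cannot form a phenoxide.
- Fallback: a protected aldehyde, setting out from 1 and 6 and returning at 4. Condensation would give (E)-3-[4-(benzyloxy)phenyl]-1-(2-hydroxy-4-methoxyphenyl)prop-2-en-1-one F13. Oxidative cyclisation as in step 2 would give 2-[4-(benzyloxy)phenyl]-7-methoxy-4H-chromen-4-one F14. Hydrogenolysis (H2, Pd/C) would give 4.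

## Further compounds

F1 | step 7 | 2-(4-hydroxy-3-iodophenyl)-7-methoxy-4H-chromen-4-one | COc1ccc2c(=O)cc(-c3ccc(O)c(I)c3)oc2c1
F2 | step 7 | 2-(3-iodo-4-methoxyphenyl)-7-methoxy-4H-chromen-4-one | COc1ccc2c(=O)cc(-c3ccc(OC)c(I)c3)oc2c1
F3 | step 7 | 7-methoxy-2-[4-methoxy-3-(4,4,5,5-tetramethyl-1,3,2-dioxaborolan-2-yl)phenyl]-4H-chromen-4-one | COc1ccc2c(=O)cc(-c3ccc(OC)c(B4OC(C)(C)C(C)(C)O4)c3)oc2c1
F4 | step 7 | 7-(benzyloxy)-2-[4-(benzyloxy)phenyl]-8-bromo-4H-chromen-4-one | O=c1cc(-c2ccc(OCc3ccccc3)cc2)oc2c(Br)c(OCc3ccccc3)ccc12
F5 | step 6 | 2-[4-(benzyloxy)phenyl]-8-bromo-7-[(di-tert-butylsilyl)oxy]-4H-chromen-4-one | CC(C)(C)[SiH](Oc1ccc2c(=O)cc(-c3ccc(OCc4ccccc4)cc3)oc2c1Br)C(C)(C)C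
F6 | step 6 | 2-[4-(benzyloxy)phenyl]-8-bromo-7-{[bromo(di-tert-butyl)silyl]oxy}-4H-chromen-4-one | CC(C)(C)[Si](Br)(Oc1ccc2c(=O)cc(-c3ccc(OCc4ccccc4)cc3)oc2c1Br)C(C)(C)C
F7 | step 9 | 4',7''-di-O-acetyl derivative of 13 | COc1ccc2c(=O)cc(-c3ccc(OC(C)=O)c(-c4c(OC(C)=O)ccc5c(=O)cc(-c6ccc(OCc7ccccc7)cc6)oc45)c3)oc2c1
F8 | step 9 | 4'-O-acetyl derivative of 13 with free 7''-hydroxyl | COc1ccc2c(=O)cc(-c3ccc(OC(C)=O)c(-c4c(O)ccc5c(=O)cc(-c6ccc(OCc7ccccc7)cc6)oc45)c3)oc2c1
F9 | step 9 | 4'-O-acetyl derivative of 14 | COc1ccc2c(=O)cc(-c3ccc(OC(C)=O)c(-c4c(OCc5ccccc5)ccc5c(=O)cc(-c6ccc(OCc7ccccc7)cc6)oc45)c3)oc2c1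
F10 | step 5 | 2-bromobenzene-1,3-diol | Oc1cccc(O)c1Br
F11 | step 5 | 1-(3-bromo-2,4-dihydroxyphenyl)ethanone | CC(=O)c1ccc(O)c(Br)c1O
F12 | step 5 | (E)-3-[4-(benzyloxy)phenyl]-1-(3-bromo-2,4-dihydroxyphenyl)prop-2-en-1-one | O=C(/C=C/c1ccc(OCc2ccccc2)cc1)c1ccc(O)c(Br)c1O
F13 | step 1 | (E)-3-[4-(benzyloxy)phenyl]-1-(2-hydroxy-4-methoxyphenyl)prop-2-en-1-one | COc1ccc(C(=O)/C=C/c2ccc(OCc3ccccc3)cc2)c(O)c1
F14 | step 1 | 2-[4-(benzyloxy)phenyl]-7-methoxy-4H-chromen-4-one | COc1ccc2c(=O)cc(-c3ccc(OCc4ccccc4)cc3)oc2c1
A1 | alternative 1 | methyl coumalate (methyl 2-oxo-2H-pyran-5-carboxylate) | COC(=O)c1ccc(=O)oc1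
A2 | alternative 1 | 7-(benzyloxy)-2-[4-(benzyloxy)phenyl]-8-(methoxyethynyl)-4H-chromen-4-one | COC#Cc1c(OCc2ccccc2)ccc2c(=O)cc(-c3ccc(OCc4ccccc4)cc3)oc12
A3 | alternative 1 | methyl 3-{7-(benzyloxy)-2-[4-(benzyloxy)phenyl]-4-oxo-4H-chromen-8-yl}-4-methoxybenzoate | COC(=O)c1ccc(OC)c(-c2c(OCc3ccccc3)ccc3c(=O)cc(-c4ccc(OCc5ccccc5)cc4)oc23)c1
A4 | alternative 2 | biaryl bis-chalcone: (E)-3-[3-(6-(benzyloxy)-3-{(E)-3-[4-(benzyloxy)phenyl]acryloyl}-2-hydroxyphenyl)-4-methoxyphenyl]-1-(2-hydroxy-4-methoxyphenyl)prop-2-en-1-one | COc1ccc(C(=O)/C=C/c2ccc(OC)c(-c3c(OCc4ccccc4)ccc(C(=O)/C=C/c4ccc(OCc5ccccc5)cc4)c3O)c2)c(O)c1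
A5 | alternative 2 | 7'',4'''-di-O-benzyl target (identical with 15) | COc1ccc2c(=O)cc(-c3ccc(OC)c(-c4c(OCc5ccccc5)ccc5c(=O)cc(-c6ccc(OCc7ccccc7)cc6)oc45)c3)oc2c1
A6 | alternative 3 | 1-[4-(benzyloxy)phenyl]-3-{2,4-difluoro-3-[2-methoxy-5-(7-methoxy-4-oxo-4H-chromen-2-yl)phenyl]phenyl}propane-1,3-dione | COc1ccc2c(=O)cc(-c3ccc(OC)c(-c4c(F)ccc(C(=O)CC(=O)c5ccc(OCc6ccccc6)cc5)c4F)c3)oc2c1
A7 | alternative 3 | 2-[4-(benzyloxy)phenyl]-7-fluoro-8-[2-methoxy-5-(7-methoxy-4-oxo-4H-chromen-2-yl)phenyl]-4H-chromen-4-one | COc1ccc2c(=O)cc(-c3ccc(OC)c(-c4c(F)ccc5c(=O)cc(-c6ccc(OCc7ccccc7)cc6)oc45)c3)oc2c1
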